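**Strategy.** The target is a 2,4,6-trihydroxyphenyl ketone of an all-Z skipped C20 tetraene (C1 = carbonyl; alkenes C5=C6, C8=C9, C11=C12, C14=C15; 17S). Everything rests on the C10–C11 disconnection. C10, the methylene between C8=C9 and C11=C12, is a propargylic carbon once all four alkenes are raised to alkynes, and C11 is then an acetylide carbon. A CuI-mediated coupling of the C11–C20 terminal 1,4-diyne (carrying the free 17S carbinol) with the C1–C10 propargylic bromide (already carrying the MOM-protected aryl ketone) gives the whole skeleton as a tetrayne in one operation. One Lindlar hydrogenation then sets all four Z-alkenes, and acid unmasks the phenol ring.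

Key step: step 9

Remark: (S)-2-propyloxirane is assumed to be purchasable in enantiopure form; chain atoms are numbered C1 (ketone carbon) to C20 (methyl).

**Route**

Step 1
Reactants: 1 phloroglucinol
Product: 2 1,3,5-tris(methoxymethoxy)benzene
Conditions: NaH (3.6 equiv), MOMCl (3.6 equiv), DMF, 0 °C → rt
Reagents that add atoms: chloromethyl methyl ether (MOMCl), COCCl
Why: Williamson-type O-alkylation of the sodium phenoxides by the hard electrophile MOMCl in DMF should favour the tris-acetal over C-alkylation.

Step 2
Reactants: 3 hex-5-ynoic acid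
Product: 5 N-methoxy-N-methylhex-5-ynamide, via hex-5-ynoyl imidazolide 4 (not isolated)
Conditions: CDI, CH2Cl2, rt; then MeNHOMe·HCl, rt
Reagents that add atoms: N,O-dimethylhydroxylamine hydrochloride, CNOC.Cl; 1,1'-carbonyldiimidazole (CDI), O=C(n1ccnc1)n1ccnc1 (imidazolyl group of intermediate 4 only)
Why: CDI activation to the acyl imidazolide followed by aminolysis is a standard Weinreb amide synthesis that leaves the terminal alkyne untouched.

Step 3
Reactants: 2 1,3,5-tris(methoxymethoxy)benzene; 5 N-methoxy-N-methylhex-5-ynamide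
Product: 8 1-[2,4,6-tris(methoxymethoxy)phenyl]hex-5-yn-1-one, via 2,4,6-tris(methoxymethoxy)phenyllithium 6 (not isolated), via dilithiated tetrahedral adduct 7 (not isolated)
Conditions: 2 (2.3 equiv), n-BuLi (2.2 equiv), THF, 0 °C; then 5 (1.0 equiv), −78 → −40 °C; aq. NH4Cl
Reagents that add atoms: n-butyllithium, [Li]CCCC (lithium of intermediates 6 and 7 only)
Why: Directed ortho-lithiation of 2 between two MOM-oxy groups gives 6, which adds to the Weinreb amide and stops at the chelated tetrahedral adduct 7 (Weinreb ketone synthesis); one extra equivalent of 6 is consumed by the alkyne C–H, which is restored on quench.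

Step 4
Reactants: 8 1-[2,4,6-tris(methoxymethoxy)phenyl]hex-5-yn-1-one; 9 4-chlorobut-2-yn-1-ol
Product: 12 10-hydroxy-1-[2,4,6-tris(methoxymethoxy)phenyl]deca-5,8-diyn-1-one, via 4-iodobut-2-yn-1-ol 10 (not isolated), via alkynylcopper of the aryl ketone 11 (not isolated)
Conditions: CuI, NaI, K2CO3, DMF, rt, argon
Reagents that add atoms: NaI, [Na+].[I-] (iodine of intermediate 10 only); CuI, [Cu]I (copper of intermediate 11 only)
Why: CuI-mediated coupling of a terminal alkyne with a propargylic halide (the chloride activated by Finkelstein exchange to iodide 10) should give the skipped diyne by SN2 attack of alkynylcopper 11 at the primary carbon, the free hydroxyl being tolerated under carbonate.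

Step 5
Reactants: 12 10-hydroxy-1-[2,4,6-tris(methoxymethoxy)phenyl]deca-5,8-diyn-1-one
Product: 13 10-bromo-1-[2,4,6-tris(methoxymethoxy)phenyl]deca-5,8-diyn-1-one
Conditions: CBr4, PPh3, CH2Cl2, −20 → 0 °C
Reagents that add atoms: carbon tetrabromide, BrC(Br)(Br)Br
Why: Appel bromination converts the primary propargylic alcohol under neutral conditions that should spare the MOM acetals, the ketone and the skipped diyne.

Step 6
Reactants: 14 (S)-2-propyloxirane; 15 lithium acetylide–ethylenediamine complex (LiC≡CH·H2NCH2CH2NH2)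
Product: 16 (4S)-hept-1-yn-4-ol
Conditions: DMSO, 0 °C → rt; aq. NH4Cl
Reagents that add atoms: none
Why: SN2 opening of the terminal epoxide by acetylide at the unsubstituted carbon leaves the C–O bond of the stereocentre intact, so the (S) configuration of 14 is carried unchanged into the carbinol (future C17).

Step 7
Reactants: 16 (4S)-hept-1-yn-4-ol; 17 (3-bromoprop-1-yn-1-yl)trimethylsilane
Product: 19 (4S)-10-(trimethylsilyl)deca-6,9-diyn-4-ol, via alkynylcopper of the heptynol 18 (not isolated)
Conditions: CuI, K2CO3, DMF, rt, argon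
Reagents that add atoms: CuI, [Cu]I (copper of intermediate 18 only)
Why: CuI-mediated alkyne–propargyl bromide coupling through alkynylcopper 18 should give the silyl-capped 1,4-diyne, the trimethylsilyl group blocking further coupling at the new terminus.

Step 8
Reactants: 19 (4S)-10-(trimethylsilyl)deca-6,9-diyn-4-ol
Product: 20 (4S)-deca-6,9-diyn-4-ol
Conditions: Bu4NF, AcOH, THF, 0 °C; used at once
Reagents that add atoms: none
Why: Fluoride-induced protodesilylation of the alkynylsilane, buffered by acetic acid, should free the terminal alkyne without base-induced propargyl–allenyl isomerisation of the 1,4-diyne.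

Step 9
Reactants: 13 10-bromo-1-[2,4,6-tris(methoxymethoxy)phenyl]deca-5,8-diyn-1-one; 20 (4S)-deca-6,9-diyn-4-ol
Product: 22 (17S)-17-hydroxy-1-[2,4,6-tris(methoxymethoxy)phenyl]icosa-5,8,11,14-tetrayn-1-one, via alkynylcopper of the decadiynol 21 (not isolated)
Conditions: CuI, Cs2CO3, DMF (degassed), 0 °C → rt, argon
Reagents that add atoms: CuI, [Cu]I (copper of intermediate 21 only)
Why: Cs2CO3 and CuI convert the terminal alkyne C11–H of 20 into alkynylcopper 21 (monovalent copper), which displaces bromide at the primary propargylic carbon C10 of 13 in an SN2 sense, so that the C10–C11 bond forms as a C(sp3)–C(sp) bond and the full C1–C20 chain is assembled. The closest known reaction type is the CuI-mediated coupling of terminal alkynes with propargylic halides to skipped 1,4-diynes, the standard entry to methylene-interrupted polyyne precursors of polyunsaturated fatty acids. No ring is closed and no stereocentre is formed; the (S)-carbinol C17 is remote from the reacting alkyne and is not touched. The step needs α-attack (SN2) rather than γ-attack (SN2', which would give an allenyne), C-alkylation rather than O-alkylation at the free C17 hydroxyl, and no prototropic shift of the 1,4-diyne units; the unhindered CH2Br terminus, the soft carbon nucleophile on copper and the weak carbonate base at room temperature under argon should secure these. The product holds the four Z-alkenes of the target as four alkynes, so that one syn-hydrogenation reveals the skipped tetraene.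

Step 10
Reactants: 22 (17S)-17-hydroxy-1-[2,4,6-tris(methoxymethoxy)phenyl]icosa-5,8,11,14-tetrayn-1-one
Product: 23 (5Z,8Z,11Z,14Z,17S)-17-hydroxy-1-[2,4,6-tris(methoxymethoxy)phenyl]icosa-5,8,11,14-tetraen-1-one
Conditions: H2 (1 atm), Lindlar catalyst (Pd on CaCO3 poisoned with Pb(OAc)2), quinoline, EtOAc, 10 °C; stopped after uptake of 4 equiv H2
Reagents that add atoms: none
Why: Lindlar semi-hydrogenation delivers H2 syn to each of the four isolated alkynes and should set all four Z-alkenes at once; quinoline and a controlled uptake limit over-reduction, and the hindered aryl ketone and the MOM acetals are inert.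

Step 11
Reactants: 23 (5Z,8Z,11Z,14Z,17S)-17-hydroxy-1-[2,4,6-tris(methoxymethoxy)phenyl]icosa-5,8,11,14-tetraen-1-one
Product: 24 (5Z,8Z,11Z,14Z,17S)-17-hydroxy-1-(2,4,6-trihydroxyphenyl)icosa-5,8,11,14-tetraen-1-one
Conditions: 3 M aq. HCl, MeOH, 45 °C, argon, dark
Reagents that add atoms: none
Why: Acid-catalysed acetal solvolysis in methanol (MOM cleavage) should release the three phenols, under conditions that the skipped tetraene and the homoallylic alcohol tolerate, as they do in acidic esterification of polyunsaturated fatty acids.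

**Compound list**

1 | phloroglucinol (benzene-1,3,5-triol) | Oc1cc(O)cc(O)c1 | starting material
2 | 1,3,5-tris(methoxymethoxy)benzene | COCOc1cc(OCOC)cc(OCOC)c1 | intermediate
3 | hex-5-ynoic acid | C#CCCCC(=O)O | starting material
4 | 1-(1H-imidazol-1-yl)hex-5-yn-1-one (hex-5-ynoyl imidazolide) | C#CCCCC(=O)n1ccnc1 | intermediate
5 | N-methoxy-N-methylhex-5-ynamide | C#CCCCC(=O)N(C)OC | intermediate
6 | 2,4,6-tris(methoxymethoxy)phenyllithium | [Li]c1c(OCOC)cc(OCOC)cc1OCOC | intermediate
7 | dilithiated tetrahedral adduct of 6 and 5 (lithium acetylide, lithium N-methoxy-N-methyl hemiaminal alkoxide) | [Li]C#CCCCC(O[Li])(N(C)OC)c1c(OCOC)cc(OCOC)cc1OCOC | intermediate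
8 | 1-[2,4,6-tris(methoxymethoxy)phenyl]hex-5-yn-1-one | C#CCCCC(=O)c1c(OCOC)cc(OCOC)cc1OCOC | intermediate
9 | 4-chlorobut-2-yn-1-ol | OCC#CCCl | starting material
10 | 4-iodobut-2-yn-1-ol | OCC#CCI | intermediate
11 | alkynylcopper of 8 (monovalent copper acetylide) | [Cu]C#CCCCC(=O)c1c(OCOC)cc(OCOC)cc1OCOC | intermediate
12 | 10-hydroxy-1-[2,4,6-tris(methoxymethoxy)phenyl]deca-5,8-diyn-1-one | OCC#CCC#CCCCC(=O)c1c(OCOC)cc(OCOC)cc1OCOC | intermediate
13 | 10-bromo-1-[2,4,6-tris(methoxymethoxy)phenyl]deca-5,8-diyn-1-one | BrCC#CCC#CCCCC(=O)c1c(OCOC)cc(OCOC)cc1OCOC | intermediate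
14 | (S)-2-propyloxirane ((S)-1,2-epoxypentane) | CCC[C@H]1CO1 | starting material
15 | lithium acetylide–ethylenediamine complex | [Li]C#C.NCCN | starting material
16 | (4S)-hept-1-yn-4-ol | CCC[C@H](O)CC#C | intermediate
17 | (3-bromoprop-1-yn-1-yl)trimethylsilane | C[Si](C)(C)C#CCBr | starting material
18 | alkynylcopper of 16 (monovalent copper acetylide) | CCC[C@H](O)CC#C[Cu] | intermediate
19 | (4S)-10-(trimethylsilyl)deca-6,9-diyn-4-ol | CCC[C@H](O)CC#CCC#C[Si](C)(C)C | intermediate
20 | (4S)-deca-6,9-diyn-4-ol | CCC[C@H](O)CC#CCC#C | intermediate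
21 | alkynylcopper of 20 (monovalent copper acetylide) | CCC[C@H](O)CC#CCC#C[Cu] | intermediate
22 | (17S)-17-hydroxy-1-[2,4,6-tris(methoxymethoxy)phenyl]icosa-5,8,11,14-tetrayn-1-one | CCC[C@H](O)CC#CCC#CCC#CCC#CCCCC(=O)c1c(OCOC)cc(OCOC)cc1OCOC | intermediate
23 | (5Z,8Z,11Z,14Z,17S)-17-hydroxy-1-[2,4,6-tris(methoxymethoxy)phenyl]icosa-5,8,11,14-tetraen-1-one | CCC[C@H](O)C/C=C\C/C=C\C/C=C\C/C=C\CCCC(=O)c1c(OCOC)cc(OCOC)cc1OCOC | intermediate
24 | (5Z,8Z,11Z,14Z,17S)-17-hydroxy-1-(2,4,6-trihydroxyphenyl)icosa-5,8,11,14-tetraen-1-one | CCC[C@H](O)C/C=C\C/C=C\C/C=C\C/C=C\CCCC(=O)c1c(O)cc(O)cc1O | target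

**Step count and risks**

Total steps: 11. Longest linear sequence: 7 steps (steps 1, 3, 4, 5, 9, 10, 11; the branch through steps 6, 7, 8 is shorter).

Steps most likely to fail:

1. Step 9 (key coupling). Two sensitive partners must react close to 1:1. Slow coupling would give time for γ-attack (SN2') to allenes, for base-induced propargyl–allenyl isomerisation of the skipped diynes, and for oxidative (Glaser) homocoupling of the alkyne. The fallback sets out from 20 (with 9) and comes back to the route at 22. Compound 20 is coupled with an excess of the cheap 4-chlorobut-2-yn-1-ol 9 under the conditions of step 4 (CuI, NaI, K2CO3, DMF) to give (11S)-tetradeca-2,5,8-triyne-1,11-diol F1, in which the C10–C11 bond is already in place. A chemoselective Appel bromination of the primary propargylic hydroxyl (CBr4, PPh3, CH2Cl2, −30 °C; the secondary carbinol reacts far more slowly) should give (4S)-14-bromotetradeca-6,9,12-triyn-4-ol F2. F2 is then coupled (CuI, Cs2CO3, DMF) with the robust monoalkyne 8, which can be used in excess and recovered, to give 22.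

2. Step 10 (semi-hydrogenation). With four alkynes in one molecule, over-reduction, an unreduced alkyne or Z-to-E isomerisation at any one site would give mixtures that are hard to separate. The fallback sets out from 12 (with 20) and comes back at 23; it halves the number of alkynes reduced at one time. Diynol 12 is semi-hydrogenated (H2, Lindlar catalyst as in step 10, quinoline, EtOAc) to (5Z,8Z)-10-hydroxy-1-[2,4,6-tris(methoxymethoxy)phenyl]deca-5,8-dien-1-one F3. Appel bromination (CBr4, PPh3) gives (5Z,8Z)-10-bromo-1-[2,4,6-tris(methoxymethoxy)phenyl]deca-5,8-dien-1-one F4. CuI/Cs2CO3 coupling of alkyne 20 at the primary allylic CH2Br (again forming C10–C11) should give (5Z,8Z,17S)-17-hydroxy-1-[2,4,6-tris(methoxymethoxy)phenyl]icosa-5,8-dien-11,14-diyn-1-one F5. Lindlar reduction of the two remaining alkynes gives 23.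

3. Step 3 (aryl ketone formation). The hindered aryllithium may act as a base toward the alkyne C–H and the α-CH2 of the amide faster than it adds, and the resulting lithium acetylide may acylate itself on unreacted amide. The fallback sets out from 6 (made from 2 as in step 3) and comes back at 8; it removes the acidic alkyne from the addition step. Aryllithium 6 is added to δ-valerolactone F6 (THF, −78 °C) to give 5-hydroxy-1-[2,4,6-tris(methoxymethoxy)phenyl]pentan-1-one F7. Dess–Martin oxidation gives 5-oxo-5-[2,4,6-tris(methoxymethoxy)phenyl]pentanal F8. Seyferth–Gilbert homologation with the Ohira–Bestmann reagent (dimethyl (1-diazo-2-oxopropyl)phosphonate, K2CO3, MeOH), to which the hindered aryl ketone is inert, should give 8.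

Further compounds
F1 | step 9 | (11S)-tetradeca-2,5,8-triyne-1,11-diol | CCC[C@H](O)CC#CCC#CCC#CCO
F2 | step 9 | (4S)-14-bromotetradeca-6,9,12-triyn-4-ol | CCC[C@H](O)CC#CCC#CCC#CCBr
F3 | step 10 | (5Z,8Z)-10-hydroxy-1-[2,4,6-tris(methoxymethoxy)phenyl]deca-5,8-dien-1-one | OC/C=C\C/C=C\CCCC(=O)c1c(OCOC)cc(OCOC)cc1OCOC
F4 | step 10 | (5Z,8Z)-10-bromo-1-[2,4,6-tris(methoxymethoxy)phenyl]deca-5,8-dien-1-one | BrC/C=C\C/C=C\CCCC(=O)c1c(OCOC)cc(OCOC)cc1OCOC
F5 | step 10 | (5Z,8Z,17S)-17-hydroxy-1-[2,4,6-tris(methoxymethoxy)phenyl]icosa-5,8-dien-11,14-diyn-1-one | CCC[C@H](O)CC#CCC#CC/C=C\C/C=C\CCCC(=O)c1c(OCOC)cc(OCOC)cc1OCOC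
F6 | step 3 | δ-valerolactone (oxan-2-one) | O=C1CCCCO1
F7 | step 3 | 5-hydroxy-1-[2,4,6-tris(methoxymethoxy)phenyl]pentan-1-one | OCCCCC(=O)c1c(OCOC)cc(OCOC)cc1OCOC
F8 | step 3 | 5-oxo-5-[2,4,6-tris(methoxymethoxy)phenyl]pentanal | O=CCCCC(=O)c1c(OCOC)cc(OCOC)cc1OCOC
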